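At late times the west run is still creeping upward, with 49.0% of the electrophile as product after 10.0 h, so I ask first where such a curve can stop. I take the runs rung by rung in time.

the same everywhere: electrophile 0.19 M

| flask | nucleophile | free base | protic impurity | temperature | remark | time |
|---|---|---|---|---|---|---|
| west | 0.16 M | 0.057 M | 9.5 mM | 20 °C | run made earlier |  |
| south | 0.29 M | 0.057 M | 9.5 mM | 32 °C | run made earlier |  |
| delta | 0.400 M | 0.0570 M | 9.50 mM | 25 °C |  | 4.0 h |
| theta | 0.285 M | 0.0570 M | 9.50 mM | 40 °C |  | 4.0 h |

- west (time / h: product / %): 2.00: 41.1; 4.00: 44.3; 5.00: 45.5; 6.00: 44.6; 8.00: 47.3; 10.0: 49.0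
- south (time / h: product / %): 0.667: 59.8; 1.33: 67.8; 2.00: 70.7; 2.50: 73.8; 3.00: 72.9; 4.00: 75.9

(each reading ± 1 percentage point)

- steps under discussion: nucleophile + acid set free <-> protonated nucleophile; electrophile + nucleophile -> acid set free + product; electrophile <-> dormant form; acid set free + free base <-> salt of the base; nucleophile + protic impurity -> quenched reagent

- the flask that ends with the higher amount of product, in percent of the electrophile charged, or "neither" when 2 percentage points or less lies between them (delta / theta / neither)
- final product, as a percentage of the electrophile charged, in delta
- final product, as a percentage of the electrophile charged, in theta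

The first rung is the burst: the south run already shows 59.8% at its first reading, 0.667 h. The next rung is the tail, which I replace by its mean slope. Between 2.00 h and 4.00 h the south run gains 5.2 percentage points, climbing more slowly than just before 2.00 h. The slope is falling, so any time reckoned from this mean errs on the short side.

The top rung is the stop itself. Each product sets free one acid. Each product also uses one nucleophile, and its acid is bound either by a second nucleophile, as protonated nucleophile, or by the free base, as salt of the base. This balance needs no order between the two binders, and I reckon it for the end point at which the nucleophile and the free base are both used up. The protic impurity quenches one nucleophile each. Adding the charges of nucleophile and free base, subtracting the protic impurity, halving, and dividing by the electrophile gives 87.5% for theta; this nucleophile budget is the product that the nucleophile and the free base can pay for with each acid bound.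

The west run has a budget of 54.6% and the south run 88.8%, and both stand below it so far. At its mean slope the south run needs 4.97 h more, a reading that carries the scatter and is longer than 4.0 h. So I expect theta, with a similar budget though warmer, to end some points under it. Delta's budget is 118%, so there the electrophile is the limiting reagent, and I put delta ahead.

The forecast gives 83% (76% to 90%) for delta and 80% (76% to 85%) for theta: “The gap is modest, but delta is favoured.”

    nucleophile + acid set free ⇌ protonated nucleophile, settled at all times (K = 26000 M⁻¹, ΔH = −18.0 kJ mol⁻¹)
    electrophile + nucleophile → acid set free + product (k = 0.00860 M⁻¹ s⁻¹, Ea = 57.0 kJ mol⁻¹)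
    electrophile ⇌ dormant form (K = 1.10, k = 9.70 × 10⁻⁴ s⁻¹, Ea = 94.0 kJ mol⁻¹, ΔH = −23.0 kJ mol⁻¹)
    acid set free + free base ⇌ salt of the base, settled at all times (K = 1100 M⁻¹, ΔH = −50.0 kJ mol⁻¹)
    nucleophile + protic impurity → quenched reagent (k = 0.0530 M⁻¹ s⁻¹, Ea = 49.0 kJ mol⁻¹)
    (constants at 40 °C)

The flask gives 87.1% in delta and 79.4% in theta, so delta ends ahead. In delta the forward step to product runs 4.1 times the forward step to dormant form at 0.202 h and 1.2 times at 4.00 h, when 10.0% stands as dormant form and 17% of the charged nucleophile is left. Delta, with its budget of 118%, reaches 99.7% at 40.0 h, whereas theta, with 0.154% of its nucleophile left by then, comes close to its budget of 87.5% at 88.5%.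

(The data stem from a simulated flask with made-up constants; the scatter is artificial.)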